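In a one-step world every substrate lost turns up at once as product, but the south-east run at 120 min has 8.2% substrate left and 21.2% product, so 70.6% of its charge stands in between, and I call that the intermediate.

| setting | south-west | south-east | west | teal | red | green | blue | amber |
|---|---|---|---|---|---|---|---|---|
| substrate | 7.6 mM | 57 mM | 20 mM | 12 mM | 6.0 mM | 20 mM | 40 mM | 12 mM |
| partner | 3 equiv | 3 equiv | 4.4 equiv | 2.00 equiv | 3.00 equiv | 3.00 equiv | 9.00 equiv | 3.00 equiv |
| scavenger | 1 equiv | 1 equiv | 1 equiv | 0.500 equiv | 1.00 equiv | 1.00 equiv | 1.00 equiv | 1.00 equiv |
| remark | run made earlier | run made earlier | run made earlier |  |  |  |  |  |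
| time |  |  |  | 4.0 h | 4.0 h | 4.0 h | 4.0 h | 4.0 h |

- south-west (time / min: product / %, substrate / %): 8.00: 1.1, 96.3; 25.0: 0, 88.3; 40.0: 2.2, 82.5; 60.0: 2.7, 79.1; 90.0: 6.1, 71.5; 120: 8.8, 65.1
- south-east (time / min: product / %, substrate / %): 20.0: 2.8, 54.7; 40.0: 5.2, 35.3; 60.0: 10.7, 23.5; 80.0: 13.8, 15.3; 90.0: 15.8, 12.5; 120: 21.2, 8.2
- west (time / min: product / %, substrate / %): 25.0: 0.5, 68.4; 50.0: 4.1, 49.0; 80.0: 9.8, 35.2; 90.0: 10.5, 29.7; 120: 17.7, 20.4

(scatter of a reading: 1 percentage point)

- the analysis behind the earlier runs scatters by 1 percentage point, standard deviation
- a reading or a percentage of product counts all its forms, free or not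

1. the flasks put in order of amount of product, in percent of the substrate charged, best first, at 4.0 h (teal / red / green / blue / amber)
2. the amount of product, in percent of the substrate charged of the flask you put first, at 4.0 h
3. the amount of product, in percent of the substrate charged of the flask you put last, at 4.0 h

I therefore run two clocks and reckon with rates. The first is the filling rate f, the share of the substrate lost per minute at the start, which I take as a constant k, read from the west run as 1.70 × 10⁻⁴ /mM/min, times the partner concentration, a pseudo-first-order view in which I hold f at its starting value although partner is spent. The second is the clearing rate c, the share of the standing intermediate that turns to product each minute, 0.00307 /min, which I read as the south-east product at 120 min divided by the in-between share summed over that time.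

Blue, the fast end, starts with f = 0.0613 /min, which is 20.0 times c, so I reckon it as a flask filled with intermediate at one stroke but 16.3 min late, that delay being the mean wait of the substrate in my view and not the moment at which the substrate is gone. Counted from that late start, the share short of product in blue falls as e^(−ct) and stands at 0.503 by 4.0 h, so I expect 49.6% in blue.

Red, the slow end, has f = 0.00307 /min, about equal to c. For equal clocks the share short of product is (1 + ft)e^(−ft), which leaves red at 16.8%. Joining the ends, the share short of product is (f·e^(−ct) − c·e^(−ft))/(f − c). With one c, a larger f gives more product, and f falls from blue through green, amber and teal to red, which is my order.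

The forecast, whose numbers differ from mine, gives blue > green > amber > teal > red, with 47% for blue (33% to 56%) and 19% for red (14% to 23%), noting of blue that “substrate is gone within an hour”.

The flasks come out as blue > green > amber > teal > red, with blue at 52.7% and red at 17.1%.

    intermediate → product (k = 5.70 × 10⁻⁵ /s)
    scavenger + released group → scavenged by-product (k = 0.130 /M/s)
    substrate + partner → intermediate + released group (k = 0.00281 /M/s)
    substrate + released group ⇌ idle adduct, settled at all times (K = 39.8 /M)
    crystals ⇌ product, rate k5*(cs5 - [product]) while solid is left; crystals form when [product] > cs5 (solubility = 7.30 mM, k = 0.00756 /s)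

At 4.00 h blue has converted >99.9% of its substrate and holds 47.3% as intermediate, on which c puts a gain of 0.0871 /h of the charge. The recipe of red with 24 mM substrate has f = 0.0123 /min, the joined rule with c gives it 38.0%, and that flask stands at 37.7% product with 51.4% intermediate.

The data are simulated from invented constants; the scatter is artificial.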